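**Retrosynthetic overview**
- The last flask attaches the C7 acyl chain by Friedel–Crafts acylation and then removes all six O-methyl groups. Methyl ether is the only protecting group used.
- The key disconnection is the furan O1–C2 bond. It is made by adding the O–H of 3,5-dimethoxyphenol across a diaryl ynone, and this C–O bond alone fixes the 2-aryl/3-aroyl pattern.
- The C3–C3a bond is then closed in the same flask by dehydrogenative C–H/C–H coupling at one of two equivalent ortho positions.
- The ynone comes from 2,4-dimethoxybenzoyl chloride and 4-ethynylanisole by acyl Sonogashira coupling.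
- All four benzene rings are bought. The furan is the only ring built (step 2).

Assumption: the SMILES has no stereocentre, stereogenic axis or double-bond geometry, so the target is achiral and "single enantiomer" calls for no stereocontrol.

**Step 1**
Reactants: 1 2,4-dimethoxybenzoyl chloride; 2 1-ethynyl-4-methoxybenzene
Product: 3 1-(2,4-dimethoxyphenyl)-3-(4-methoxyphenyl)prop-2-yn-1-one
Conditions: PdCl2(PPh3)2 (2 mol %), CuI (4 mol %), Et3N (1.5 equiv), THF, rt, 3 h
Reagents that add atoms: none
Why: Acyl Sonogashira coupling, in which the aroyl chloride adds oxidatively to zerovalent palladium, the alkynyl group is handed over from copper, and reductive elimination gives the ynone at a temperature too low for decarbonylation; no stereocentre is formed.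

**Step 2**
Reactants: 3 1-(2,4-dimethoxyphenyl)-3-(4-methoxyphenyl)prop-2-yn-1-one; 4 3,5-dimethoxyphenol
Product: 6 (2,4-dimethoxyphenyl)[4,6-dimethoxy-2-(4-methoxyphenyl)-1-benzofuran-3-yl]methanone, via aryl enol ether 5 (not isolated)
Conditions: Cs2CO3 (20 mol %), 4 Å MS, 1,4-dioxane, 60 °C, 4 h; then PivOH (0.5 equiv), Pd(OAc)2 (10 mol %), AgOAc (2.5 equiv), 100 °C, 16 h
Reagents that add atoms: none
Why: Proposed new method: a one-flask dehydrogenative [3+2] annulation of a free phenol with a diaryl ynone, in which caesium 3,5-dimethoxyphenoxide first adds 1,4 to 3 so that oxygen ends on the anisyl-bearing β-carbon (the O1–C2 bond, which alone fixes the 2-aryl/3-aroyl pattern); the push-pull enol ether 5 then equilibrates E/Z by reversible C-protonation with PivOH, is palladated by divalent palladium at its nucleophilic α-carbon, undergoes pivalate-assisted C–H cleavage at either of the two equivalent, doubly methoxy-activated ortho positions to a six-membered palladacycle, and reductive elimination closes C3–C3a while AgOAc returns zerovalent palladium to divalent palladium; the closest known reaction types are the base-catalysed oxa-Michael addition of phenols to ynones and the Pd(OAc)2/CF3CO2Ag dehydrogenative closure of 3-aryloxyacrylates to benzofuran-3-carboxylates (and of N-aryl enaminones to indoles), neither shown on a fully substituted β-aryl-β-aryloxy enone nor merged with the C–O step to give a 2-aryl-3-aroylbenzofuran; no stereocentre is formed.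

**Step 3**
Reactants: 6 (2,4-dimethoxyphenyl)[4,6-dimethoxy-2-(4-methoxyphenyl)-1-benzofuran-3-yl]methanone; 7 3-(4-methoxyphenyl)propanoyl chloride
Product: 9 1-[3-(2,4-dihydroxybenzoyl)-4,6-dihydroxy-2-(4-hydroxyphenyl)-1-benzofuran-7-yl]-3-(4-hydroxyphenyl)propan-1-one (target CNP0181782.0), via hexamethyl ether 8 (not isolated)
Conditions: SnCl4 (2.5 equiv), CH2Cl2, 0 °C to rt, 3 h; then BBr3 (12 equiv), −78 °C to rt, 16 h; then ice-water
Reagents that add atoms: none
Why: Friedel–Crafts acylation goes to C7, because C2 and C3 are blocked, C5 lies between two methoxy groups, the other rings carry fewer donors or the complexed carbonyl, and 2,3-disubstituted 4,6-dimethoxybenzofurans are known to be acylated at C7, after which BBr3 ether cleavage in the same CH2Cl2 solution removes all six methyl groups, following the acylate-then-dealkylate one-flask practice used for 3-aroyl-2-arylbenzothiophenes; no stereocentre is formed.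

**Compound list**
1 | 2,4-dimethoxybenzoyl chloride | COc1ccc(C(=O)Cl)c(OC)c1 | starting material
2 | 1-ethynyl-4-methoxybenzene (4-ethynylanisole) | C#Cc1ccc(OC)cc1 | starting material
3 | 1-(2,4-dimethoxyphenyl)-3-(4-methoxyphenyl)prop-2-yn-1-one | COc1ccc(cc1)C#CC(=O)c1ccc(OC)cc1OC | intermediate
4 | 3,5-dimethoxyphenol | COc1cc(O)cc(OC)c1 | starting material
5 | (Z)-1-(2,4-dimethoxyphenyl)-3-(3,5-dimethoxyphenoxy)-3-(4-methoxyphenyl)prop-2-en-1-one (Z isomer from anti addition drawn; E and Z interconvert in the flask and both lead to 6) | COc1ccc(cc1)/C(Oc1cc(OC)cc(OC)c1)=C/C(=O)c1ccc(OC)cc1OC | intermediate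
6 | (2,4-dimethoxyphenyl)[4,6-dimethoxy-2-(4-methoxyphenyl)-1-benzofuran-3-yl]methanone | COc1ccc(cc1)-c1oc2cc(OC)cc(OC)c2c1C(=O)c1ccc(OC)cc1OC | intermediate
7 | 3-(4-methoxyphenyl)propanoyl chloride | COc1ccc(CCC(=O)Cl)cc1 | starting material
8 | 1-[3-(2,4-dimethoxybenzoyl)-4,6-dimethoxy-2-(4-methoxyphenyl)-1-benzofuran-7-yl]-3-(4-methoxyphenyl)propan-1-one | COc1ccc(CCC(=O)c2c(OC)cc(OC)c3c(C(=O)c4ccc(OC)cc4OC)c(-c4ccc(OC)cc4)oc23)cc1 | intermediate
9 | 1-[3-(2,4-dihydroxybenzoyl)-4,6-dihydroxy-2-(4-hydroxyphenyl)-1-benzofuran-7-yl]-3-(4-hydroxyphenyl)propan-1-one (achiral) | O=C(CCc1ccc(O)cc1)c1c(O)cc(O)c2c(C(=O)c3ccc(O)cc3O)c(-c3ccc(O)cc3)oc12 | target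

**Total step count:** 3
**Longest linear sequence:** 3 (1 or 2 → 3 → 6 → 9)

**Steps most likely to fail, with fallbacks**

*Step 2 (the new annulation).*
- The crowded trisubstituted enol ether may resist α-palladation.
- Carboxylate or traces of water may cleave it to the 1,3-diketone and 4.
- The phenoxide may attack through carbon.

The fallback uses known chemistry only, sets out from 4 (together with 3) and comes back at 6. Iodinate 4 with N-iodosuccinimide (MeCN, 0 °C) and separate the 4-iodo isomer to obtain 2-iodo-3,5-dimethoxyphenol F1. Add it to ynone 3 (K2CO3, DMF, 50 °C) to give (Z)-1-(2,4-dimethoxyphenyl)-3-(2-iodo-3,5-dimethoxyphenoxy)-3-(4-methoxyphenyl)prop-2-en-1-one F2. Close the furan by the established intramolecular Heck reaction of 2-iodoaryl vinylogous esters (Pd(OAc)2, PPh3, Et3N, MeCN, 80 °C), which delivers 6 without any oxidant.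

*Step 3 (acylation and six-fold dealkylation in one flask).*
- Any C5 acylation cannot be removed before deprotection.
- SnCl4 residues may slow the cleavage and leave partial methyl ethers.

The fallback moves the acyl group to the start, sets out from 4 and 7 and comes back at 8. Ortho-acylate 4 with 7 (AlCl3, CH2Cl2, 0 °C to rt) to the chelated ketone 1-(2-hydroxy-4,6-dimethoxyphenyl)-3-(4-methoxyphenyl)propan-1-one F3. Its only free OH sits next to the acyl group and it has only one free ortho C–H. Run the conditions of step 2 on F3 and 3, using a full equivalent of Cs2CO3 for the chelated phenol. This passes through (Z)-1-(2,4-dimethoxyphenyl)-3-{3,5-dimethoxy-2-[3-(4-methoxyphenyl)propanoyl]phenoxy}-3-(4-methoxyphenyl)prop-2-en-1-one F4 and can only give 8. Isolate and chromatograph 8, then treat it with BBr3 alone (CH2Cl2, −78 °C to rt) to reach 9.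

*Step 1 (acyl Sonogashira).*
- The electron-rich, ortho-substituted aroyl chloride may react slowly.
- Alkyne homocoupling or hydrolysis may then take over.

The fallback sets out from 2 and comes back at 3. It builds the carbonyl from gas instead of from an acid chloride. This is a carbonylative Sonogashira coupling of commercial 1-iodo-2,4-dimethoxybenzene, CO (1 atm) and 2 (PdCl2(PPh3)2, CuI, Et3N, THF, rt). Electron-rich aryl iodides favour CO insertion over direct coupling, and no new isolated compound is made.

**Further compounds**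
F1 | step 2 | 2-iodo-3,5-dimethoxyphenol | COc1cc(O)c(I)c(OC)c1
F2 | step 2 | (Z)-1-(2,4-dimethoxyphenyl)-3-(2-iodo-3,5-dimethoxyphenoxy)-3-(4-methoxyphenyl)prop-2-en-1-one | COc1ccc(cc1)/C(Oc1cc(OC)cc(OC)c1I)=C/C(=O)c1ccc(OC)cc1OC
F3 | step 3 | 1-(2-hydroxy-4,6-dimethoxyphenyl)-3-(4-methoxyphenyl)propan-1-one | COc1ccc(CCC(=O)c2c(O)cc(OC)cc2OC)cc1
F4 | step 3 | (Z)-1-(2,4-dimethoxyphenyl)-3-{3,5-dimethoxy-2-[3-(4-methoxyphenyl)propanoyl]phenoxy}-3-(4-methoxyphenyl)prop-2-en-1-one | COc1ccc(cc1)/C(Oc1cc(OC)cc(OC)c1C(=O)CCc1ccc(OC)cc1)=C/C(=O)c1ccc(OC)cc1OC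
F0 | step 1 | none | none
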